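All runs stem from a simulated flask with constants of no real substance.

The E balance comes first: an X holds two E but counts as one Q, so a Q parked as X costs two E. The autumn run shows this at 8.00 min, where E has lost 55.7% of its charge and Q reads 27.8%, half of that loss. So at that reading Q can be told from the E left, and I take half of the E lost as my working measure of Q. But Q standing free costs one E, not two, and the noon run at 8.00 min reads 9.8% of Q against 17.2% of E lost, a ratio of 0.570, so this measure may read low.

in all of them: E 25 mM; L 27.5 mM
- noon: G 2.8 mM; run made earlier
- autumn: G 14 mM; run made earlier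
- Wednesday's: G 5.0 mM; time 15 min
- Friday's: G 20 mM; time 15 min
- Sunday's: G 10 mM; time 15 min
- Monday's: G 8.0 mM; time 15 min

| run | time / min | Q / % | E / % |
|---|---|---|---|
| noon | 0.667 | 0.3 | 99.8 |
| noon | 1.00 | 1.2 | 100.6 |
| noon | 2.00 | 1.9 | 97.5 |
| noon | 4.00 | 2.0 | 93.3 |
| noon | 8.00 | 9.8 | 82.8 |
| autumn | 0.667 | 1.1 | 98.4 |
| autumn | 1.00 | 0.1 | 96.1 |
| autumn | 2.00 | 4.7 | 90.7 |
| autumn | 4.00 | 13.6 | 71.8 |
| autumn | 8.00 | 27.8 | 44.3 |

(each reading ± 1 percentage point)

- percentages count the E that a species holds: one X or Z counts as two
- Q is meant together with its X
- steps thought possible: L + G -> D; E + D -> J; J -> G + Q; E + Q <-> X; 2 E -> Z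
- in an amount of Q, one X counts as one Q

1. the flasks by amount of Q, in percent of the E charged, highest first, at 15 min (Wednesday's / Friday's / Sunday's / Monday's)
2. the amount of Q, in percent of the E charged of the flask you put first, at 15 min
3. the amount of Q, in percent of the E charged of the flask you put last, at 15 min

I replace the curve of ln cE by one straight line. Over the last window of the autumn run I get κ = 0.00862 /mM/min, the fall of ln cE per minute and per mM of G charged, a pseudo-first-order constant taken per unit of catalyst. The noon run gives 0.0107 /mM/min over the same window, which is higher. But E moved only 10 percentage points there against 27 points in the autumn run, with a scatter of 1 point on each reading, so I keep the autumn value.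

The line doesn't start at zero, though: the autumn readings put its start at a lag of 1.26 min. With that lag I reckon that Friday's keeps 9.34% of its E, so my working measure puts Q at 45.3%. For Wednesday's I reckon 55.3% of its E kept, so the same measure puts Q at 22.4%.

Friday's invites an objection. Each Q has spent one L, and each G standing as D or J holds another. My Q in Friday's takes 11.3 mM of L and leaves 16.2 mM, less than the 20 mM of G, so κ may sag late in Friday's and my reckoned E there may come out too low.

The forecast gives Friday's > Sunday's > Monday's > Wednesday's, with 47% (41% to 55%) and 24% (20% to 28%). Its top stands above mine, “allowing for some free Q and some L depletion”.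

The flasks give Friday's > Sunday's > Monday's > Wednesday's, with 48.7% for Friday's and 24.3% for Wednesday's.

    L + G → D (k = 0.360 /M/s)
    E + D → J (k = 0.120 /M/s)
    J → G + Q (k = 0.0180 /s)
    E + Q ⇌ X, settled at all times (K = 940 /M)
    2 E → Z (k = 7.10 × 10⁻⁵ /M/s)

At the end of Friday's, L stands at 7.8% of its charge and E at 13%. Read back through the same lag, that E gives a κ of 0.00739 /mM/min, below the autumn value. The same flask as Friday's with 47 mM of L ends with 8.62% of its E, which gives a κ of 0.00892 /mM/min.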